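**Plan**
- Cuts: C7=C8 (Wittig) and C7'=C8' (Julia–Kocienski) release crocetin dialdehyde (C20) and two C10 ring pieces. In each ring piece the last cut is the ring bond between the CH2 (C2 or C2') and the gem-dimethyl carbon (C1 or C1').
- Forward: a Negishi coupling assembles an acyclic Z-dienone, and in the same operation that bond is closed once, by an intramolecular Michael addition, to give racemic ethyl 2,6,6-trimethyl-4-oxocyclohex-2-ene-1-carboxylate. This keto ester feeds both the ε ring and the β ring; the ε piece is joined to the dialdehyde first, the β piece last.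
- Enabling feature: in each ring the CH2 (C2) is next to the oxygen-bearing C3, so a C3 ketone makes it an enolate carbon. The quaternary C1 is β to C7 through C6, so a C7 ester on a C6=C1 double bond makes it a Michael acceptor carbon. The cis C4=C5 bond holds the two ends in reach.
- Stereochemistry: C3' and C3 by catalytic asymmetric transfer hydrogenation (two catalyst antipodes). C6' is relayed from C3' by face-selective protonation of the ester enolate. C4 is relayed from C3 by hydroxyl-directed epoxidation and E1cB opening.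

Key step: step 2

Remark: keto ester 9 is racemic and labile at C1 by design, so 10, 11, 20 and 21 are carried as C1 epimers; 4 and 17 are taken as catalogue compounds.

Step 1
Reactants: 1 pentane-2,4-dione
Product: 3 (2Z)-4-oxopent-2-en-2-yl trifluoromethanesulfonate, via lithium acetylacetonate 2 (not isolated)
Conditions: Tf2O, aq. LiOH, toluene, 5 °C
Reagents that add atoms: trifluoromethanesulfonic anhydride, O=S(=O)(OS(=O)(=O)C(F)(F)F)C(F)(F)F
Why: The lithium-chelated enolate 2 holds the enolate oxygen cis to the acetyl group, so O-sulfonylation should give the Z enol triflate (stereoselective enol triflate formation from a 1,3-dicarbonyl compound).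

Step 2
Reactants: 3 (2Z)-4-oxopent-2-en-2-yl trifluoromethanesulfonate; 4 ethyl 2-bromo-3-methylbut-2-enoate
Product: 9 ethyl (1RS)-2,6,6-trimethyl-4-oxocyclohex-2-ene-1-carboxylate, via alkenylzinc bromide 5 (not isolated), via Z-dienone 6 (not isolated), via pyran valence tautomer 7 (not isolated), via sodium dienolate 8 (not isolated)
Conditions: 4, Zn, LiCl, THF, 25 °C; then 3, Pd(PPh3)4 (5 mol %), THF, 50 °C; aq. NH4Cl wash, solvent switch to EtOH (solution carried on); NaOEt (1.1 equiv), 0 → 25 °C; then AcOH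
Reagents that add atoms: none
Why: Zinc inserts into the ester-activated alkenyl C–Br bond and Negishi cross-coupling of 5 with the enol triflate, with retention at both sp2 carbons, gives the Z-dienone 6, which rests in solution as its pyran valence tautomer 7 (oxa-6π electrocyclisation, favoured by the gem-dimethyl carbon and the push-pull ester) and returns to the open form by thermal retro-oxa-6π opening; ethoxide deprotonates the acetyl CH3 of the open form, and the enolate carbon adds to the gem-dimethyl β-carbon of the alkylidene ester and closes the carbocycle to the sodium dienolate 8, which acetic acid protonates to 9. The closest known reaction type is the base-mediated intramolecular Michael addition of a methyl ketone enolate to an alkylidene ester, as used in isophorone-type and Hagemann-ester cyclohexenone syntheses. The carbocycle closes in a 6-endo-trig mode with the enolate C=C inside the forming ring, the same bond reorganisation as a disrotatory 6π electrocyclisation of a 2-oxido-5-alkoxycarbonyl hexatriene, so the donor and acceptor ends reinforce each other, whereas the oxygen ring of 7 closes and reopens by 6π electrocyclisation and is not carried further. The only stereocentre formed, C1 of 9, arises on protonation of the planar dienolate and is deliberately left racemic and epimerisable, because it is rewritten in step 5 and erased in step 12. The step needs C–C bond formation at the quaternary carbon in preference to Claisen attack on the ester carbonyl and to aldol aromatisation through an isopropylidene methyl group; the cis C=C set by the Z enol triflate holds the enolate carbon next to the alkylidene carbon, the acetyl CH3 is the most acidic site, and the product is withdrawn as the weakly basic vinylogous β-keto ester enolate 8.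

Step 3
Reactants: 9 ethyl (1RS)-2,6,6-trimethyl-4-oxocyclohex-2-ene-1-carboxylate
Product: 10 ethyl (1RS,4R)-4-hydroxy-2,6,6-trimethylcyclohex-2-ene-1-carboxylate
Conditions: RuCl[(R,R)-TsDPEN](p-cymene) (1 mol %), HCO2H/Et3N (5:2), CH2Cl2, 25 °C
Reagents that add atoms: none
Why: Noyori–Ikariya asymmetric transfer hydrogenation should reduce the enone carbonyl 1,2 under catalyst control, the (R,R) ligand giving the (4R)-carbinol by the aryl ketone model with the ring C=C in the place of the arene, while C1 equilibrates through the enol under the amine so that each molecule can react through its matched pairing.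

Step 4
Reactants: 10 ethyl (1RS,4R)-4-hydroxy-2,6,6-trimethylcyclohex-2-ene-1-carboxylate
Product: 11 ethyl (1RS,4R)-4-[(tert-butyldimethylsilyl)oxy]-2,6,6-trimethylcyclohex-2-ene-1-carboxylate
Conditions: TBSCl, imidazole, DMF, 25 °C
Reagents that add atoms: tert-butyldimethylsilyl chloride, CC(C)(C)[Si](C)(C)Cl
Why: Standard silylation of the secondary allylic alcohol, which also installs the bulky group that fixes the ring conformation for step 5.

Step 5
Reactants: 11 ethyl (1RS,4R)-4-[(tert-butyldimethylsilyl)oxy]-2,6,6-trimethylcyclohex-2-ene-1-carboxylate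
Product: 13 ethyl (1R,4R)-4-[(tert-butyldimethylsilyl)oxy]-2,6,6-trimethylcyclohex-2-ene-1-carboxylate, via lithium ester enolate 12 (not isolated)
Conditions: LiN(i-Pr)2 (1.5 equiv), THF/DMPU, −78 → −20 °C; then AcOH, −78 °C
Reagents that add atoms: none
Why: Deprotonation gives the planar ester dienolate 12 from both C1 epimers, and kinetic protonation at the α-carbon should occur anti to the pseudo-axial C6 methyl group, which the pseudo-equatorial silyloxy group at C4 places on the opposite ring face, so that the new C1–H is cis to the silyloxy group and the ester trans to it (deconjugative enolate protonation, 1,4-relay of configuration).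

Step 6
Reactants: 13 ethyl (1R,4R)-4-[(tert-butyldimethylsilyl)oxy]-2,6,6-trimethylcyclohex-2-ene-1-carboxylate
Product: 14 [(1R,4R)-4-[(tert-butyldimethylsilyl)oxy]-2,6,6-trimethylcyclohex-2-en-1-yl]methanol
Conditions: i-Bu2AlH (2.5 equiv), CH2Cl2, −78 → 0 °C; Rochelle salt work-up
Reagents that add atoms: none
Why: i-Bu2AlH reduces the ester to the primary alcohol in a non-basic medium, so the adjacent C1 stereocentre is not touched (ester reduction).

Step 7
Reactants: 14 [(1R,4R)-4-[(tert-butyldimethylsilyl)oxy]-2,6,6-trimethylcyclohex-2-en-1-yl]methanol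
Product: 15 5-({[(1R,4R)-4-[(tert-butyldimethylsilyl)oxy]-2,6,6-trimethylcyclohex-2-en-1-yl]methyl}sulfanyl)-1-phenyl-1H-tetrazole
Conditions: 1-phenyl-1H-tetrazole-5-thiol, PPh3, DIAD, THF, 0 → 25 °C
Reagents that add atoms: 1-phenyl-1H-tetrazole-5-thiol, Sc1nnnn1-c1ccccc1
Why: Mitsunobu thioetherification of the primary alcohol with the acidic tetrazole thiol, the silyl ether masking the secondary hydroxyl.

Step 8
Reactants: 15 5-({[(1R,4R)-4-[(tert-butyldimethylsilyl)oxy]-2,6,6-trimethylcyclohex-2-en-1-yl]methyl}sulfanyl)-1-phenyl-1H-tetrazole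
Product: 16 5-({[(1R,4R)-4-[(tert-butyldimethylsilyl)oxy]-2,6,6-trimethylcyclohex-2-en-1-yl]methyl}sulfonyl)-1-phenyl-1H-tetrazole
Conditions: (NH4)6Mo7O24·4H2O (10 mol %), 30% H2O2, EtOH, 0 → 25 °C
Reagents that add atoms: hydrogen peroxide, OO
Why: Molybdate-catalysed peroxide oxidation takes the sulfide to the sulfone faster than it epoxidises the trisubstituted alkene (sulfide oxidation in preparation for Julia–Kocienski olefination).

Step 9
Reactants: 16 5-({[(1R,4R)-4-[(tert-butyldimethylsilyl)oxy]-2,6,6-trimethylcyclohex-2-en-1-yl]methyl}sulfonyl)-1-phenyl-1H-tetrazole; 17 (2E,4E,6E,8E,10E,12E,14E)-2,6,11,15-tetramethylhexadeca-2,4,6,8,10,12,14-heptaenedial (crocetin dialdehyde)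
Product: 19 (2E,4E,6E,8E,10E,12E,14E,16E)-17-[(1R,4R)-4-[(tert-butyldimethylsilyl)oxy]-2,6,6-trimethylcyclohex-2-en-1-yl]-2,6,11,15-tetramethylheptadeca-2,4,6,8,10,12,14,16-octaenal, via potassium sulfonyl carbanion 18 (not isolated)
Conditions: KN(SiMe3)2 (1.1 equiv), DME, −60 °C; then 17 (3 equiv), −60 → 25 °C
Reagents that add atoms: none
Why: Julia–Kocienski olefination of the α-branched alkyl tetrazolyl sulfone with one formyl group of the excess dialdehyde should give the E-disubstituted C=C by addition, Smiles rearrangement and anti elimination, the ring C1 stereocentre being β to the carbanion and therefore safe.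

Step 10
Reactants: 9 ethyl (1RS)-2,6,6-trimethyl-4-oxocyclohex-2-ene-1-carboxylate
Product: 20 ethyl (1RS,4S)-4-hydroxy-2,6,6-trimethylcyclohex-2-ene-1-carboxylate
Conditions: RuCl[(S,S)-TsDPEN](p-cymene) (1 mol %), HCO2H/Et3N (5:2), CH2Cl2, 25 °C
Reagents that add atoms: none
Why: The same Noyori–Ikariya transfer hydrogenation with the antipodal catalyst should give the (4S)-carbinol, and the C1 configuration is irrelevant here because it is erased in step 12.

Step 11
Reactants: 20 ethyl (1RS,4S)-4-hydroxy-2,6,6-trimethylcyclohex-2-ene-1-carboxylate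
Product: 21 ethyl (1RS,2R,3S,4S)-2,3-epoxy-4-hydroxy-2,6,6-trimethylcyclohexane-1-carboxylate (oxirane cis to the hydroxyl)
Conditions: mCPBA, NaHCO3, CH2Cl2, 0 °C
Reagents that add atoms: 3-chloroperoxybenzoic acid, OOC(=O)c1cccc(Cl)c1
Why: Hydrogen-bond-directed peracid epoxidation of the cyclic allylic alcohol delivers oxygen to the face of the hydroxyl group, so both oxirane carbons carry oxygen cis to the C4 hydroxyl whichever the configuration at C1.

Step 12
Reactants: 21 ethyl (1RS,2R,3S,4S)-2,3-epoxy-4-hydroxy-2,6,6-trimethylcyclohexane-1-carboxylate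
Product: 22 ethyl (3R,4S)-3,4-dihydroxy-2,6,6-trimethylcyclohex-1-ene-1-carboxylate (cis-diol)
Conditions: NaOEt (0.3 equiv), EtOH, 0 → 25 °C
Reagents that add atoms: none
Why: Ethoxide forms the ester enolate, which opens the adjacent oxirane by E1cB elimination to the conjugated ester, so that C1 is erased, the oxirane oxygen stays on C3 with its configuration and the diol is cis (β,γ-epoxy ester to γ-hydroxy-α,β-unsaturated ester isomerisation).

Step 13
Reactants: 22 ethyl (3R,4S)-3,4-dihydroxy-2,6,6-trimethylcyclohex-1-ene-1-carboxylate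
Product: 23 ethyl (3R,4S)-3,4-bis[(tert-butyldimethylsilyl)oxy]-2,6,6-trimethylcyclohex-1-ene-1-carboxylate
Conditions: TBSOTf (2.5 equiv), 2,6-lutidine, CH2Cl2, −40 → 0 °C
Reagents that add atoms: tert-butyldimethylsilyl trifluoromethanesulfonate, CC(C)(C)[Si](C)(C)OS(=O)(=O)C(F)(F)F
Why: The silyl triflate silylates both the secondary and the hindered allylic hydroxyl (silyl ether formation).

Step 14
Reactants: 23 ethyl (3R,4S)-3,4-bis[(tert-butyldimethylsilyl)oxy]-2,6,6-trimethylcyclohex-1-ene-1-carboxylate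
Product: 24 [(3R,4S)-3,4-bis[(tert-butyldimethylsilyl)oxy]-2,6,6-trimethylcyclohex-1-en-1-yl]methanol
Conditions: i-Bu2AlH (3 equiv), CH2Cl2, −78 → 0 °C; Rochelle salt work-up
Reagents that add atoms: none
Why: i-Bu2AlH reduces the hindered conjugated ester 1,2 to the primary allylic alcohol (ester reduction).

Step 15
Reactants: 24 [(3R,4S)-3,4-bis[(tert-butyldimethylsilyl)oxy]-2,6,6-trimethylcyclohex-1-en-1-yl]methanol
Product: 26 {[(3R,4S)-3,4-bis[(tert-butyldimethylsilyl)oxy]-2,6,6-trimethylcyclohex-1-en-1-yl]methyl}triphenylphosphonium bromide, via allylic bromide 25 (not isolated)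
Conditions: CBr4 (1.2 equiv), PPh3 (2.5 equiv), CH2Cl2, 0 → 25 °C; then MeCN, 45 °C
Reagents that add atoms: carbon tetrabromide, BrC(Br)(Br)Br; triphenylphosphine, c1ccc(cc1)P(c1ccccc1)c1ccccc1
Why: Appel bromination gives the primary allylic bromide 25 under neutral conditions that keep the allylic silyl ether, and the excess phosphine quaternises it by SN2 displacement.

Step 16
Reactants: 26 {[(3R,4S)-3,4-bis[(tert-butyldimethylsilyl)oxy]-2,6,6-trimethylcyclohex-1-en-1-yl]methyl}triphenylphosphonium bromide; 19 (2E,4E,6E,8E,10E,12E,14E,16E)-17-[(1R,4R)-4-[(tert-butyldimethylsilyl)oxy]-2,6,6-trimethylcyclohex-2-en-1-yl]-2,6,11,15-tetramethylheptadeca-2,4,6,8,10,12,14,16-octaenal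
Product: 28 (all-E)-(3S,4R,3'R,6'R)-3,4,3'-tris[(tert-butyldimethylsilyl)oxy]-β,ε-carotene, via phosphorus ylide 27 (not isolated)
Conditions: NaN(SiMe3)2 (1.05 equiv), THF, −78 → 0 °C; then 19, −78 → 25 °C
Reagents that add atoms: none
Why: Wittig olefination of the semi-stabilised allylic ylide 27 with the polyenal should give the E-alkene, the Z isomer being disfavoured by the flanking ring methyl groups, and the silyloxy groups are too poor as leaving groups to be lost from the ylide.

Step 17
Reactants: 28 (all-E)-(3S,4R,3'R,6'R)-3,4,3'-tris[(tert-butyldimethylsilyl)oxy]-β,ε-carotene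
Product: 29 (all-E)-(3S,4R,3'R,6'R)-β,ε-carotene-3,4,3'-triol
Conditions: Bu4NF (6 equiv), AcOH (6 equiv), THF, 25 → 40 °C
Reagents that add atoms: none
Why: Fluoride cleaves the three silyl ethers under buffered, non-acidic conditions that spare the two allylic alcohols and the polyene (desilylation).

**Compound list**
1 | pentane-2,4-dione | CC(=O)CC(C)=O | starting material
2 | lithium (2Z)-4-oxopent-2-en-2-olate (lithium acetylacetonate) | CC(=O)/C=C(/C)[O-].[Li+] | intermediate
3 | (2Z)-4-oxopent-2-en-2-yl trifluoromethanesulfonate | CC(=O)/C=C(/C)OS(=O)(=O)C(F)(F)F | intermediate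
4 | ethyl 2-bromo-3-methylbut-2-enoate | CCOC(=O)C(Br)=C(C)C | starting material
5 | ethyl 2-(bromozincio)-3-methylbut-2-enoate | CCOC(=O)C([Zn]Br)=C(C)C | intermediate
6 | ethyl (3Z)-3-methyl-5-oxo-2-(propan-2-ylidene)hex-3-enoate | CCOC(=O)C(=C(C)C)/C(C)=C\C(C)=O | intermediate
7 | ethyl 2,2,4,6-tetramethyl-2H-pyran-3-carboxylate | CCOC(=O)C1=C(C)C=C(C)OC1(C)C | intermediate
8 | sodium 4-(ethoxycarbonyl)-3,5,5-trimethylcyclohexa-1,3-dien-1-olate | CCOC(=O)C1=C(C)C=C([O-])CC1(C)C.[Na+] | intermediate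
9 | ethyl (1RS)-2,6,6-trimethyl-4-oxocyclohex-2-ene-1-carboxylate | CCOC(=O)C1C(C)=CC(=O)CC1(C)C | intermediate
10 | ethyl (1RS,4R)-4-hydroxy-2,6,6-trimethylcyclohex-2-ene-1-carboxylate | CCOC(=O)C1C(C)=C[C@H](O)CC1(C)C | intermediate
11 | ethyl (1RS,4R)-4-[(tert-butyldimethylsilyl)oxy]-2,6,6-trimethylcyclohex-2-ene-1-carboxylate | CCOC(=O)C1C(C)=C[C@H](O[Si](C)(C)C(C)(C)C)CC1(C)C | intermediate
12 | lithium ester enolate of 11 (planar at C1) | CCOC([O-])=C1C(C)=C[C@H](O[Si](C)(C)C(C)(C)C)CC1(C)C.[Li+] | intermediate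
13 | ethyl (1R,4R)-4-[(tert-butyldimethylsilyl)oxy]-2,6,6-trimethylcyclohex-2-ene-1-carboxylate (ester trans to silyloxy) | CC1=C[C@H](O[Si](C)(C)C(C)(C)C)CC(C)(C)[C@H]1C(=O)OCC | intermediate
14 | [(1R,4R)-4-[(tert-butyldimethylsilyl)oxy]-2,6,6-trimethylcyclohex-2-en-1-yl]methanol | CC1=C[C@H](O[Si](C)(C)C(C)(C)C)CC(C)(C)[C@H]1CO | intermediate
15 | 5-({[(1R,4R)-4-[(tert-butyldimethylsilyl)oxy]-2,6,6-trimethylcyclohex-2-en-1-yl]methyl}sulfanyl)-1-phenyl-1H-tetrazole | CC1=C[C@H](O[Si](C)(C)C(C)(C)C)CC(C)(C)[C@H]1CSc1nnnn1-c1ccccc1 | intermediate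
16 | 5-({[(1R,4R)-4-[(tert-butyldimethylsilyl)oxy]-2,6,6-trimethylcyclohex-2-en-1-yl]methyl}sulfonyl)-1-phenyl-1H-tetrazole | CC1=C[C@H](O[Si](C)(C)C(C)(C)C)CC(C)(C)[C@H]1CS(=O)(=O)c1nnnn1-c1ccccc1 | intermediate
17 | (2E,4E,6E,8E,10E,12E,14E)-2,6,11,15-tetramethylhexadeca-2,4,6,8,10,12,14-heptaenedial (crocetin dialdehyde) | O=C/C(C)=C/C=C/C(C)=C/C=C/C=C(C)/C=C/C=C(C)/C=O | starting material
18 | potassium α-sulfonyl carbanion of 16 | CC1=C[C@H](O[Si](C)(C)C(C)(C)C)CC(C)(C)[C@H]1[CH-]S(=O)(=O)c1nnnn1-c1ccccc1.[K+] | intermediate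
19 | (2E,4E,6E,8E,10E,12E,14E,16E)-17-[(1R,4R)-4-[(tert-butyldimethylsilyl)oxy]-2,6,6-trimethylcyclohex-2-en-1-yl]-2,6,11,15-tetramethylheptadeca-2,4,6,8,10,12,14,16-octaenal | CC1=C[C@H](O[Si](C)(C)C(C)(C)C)CC(C)(C)[C@H]1/C=C/C(C)=C/C=C/C(C)=C/C=C/C=C(C)/C=C/C=C(C)/C=O | intermediate
20 | ethyl (1RS,4S)-4-hydroxy-2,6,6-trimethylcyclohex-2-ene-1-carboxylate | CCOC(=O)C1C(C)=C[C@@H](O)CC1(C)C | intermediate
21 | ethyl (1RS,2R,3S,4S)-2,3-epoxy-4-hydroxy-2,6,6-trimethylcyclohexane-1-carboxylate (oxirane cis to hydroxyl) | CCOC(=O)C1[C@@]2(C)O[C@H]2[C@@H](O)CC1(C)C | intermediate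
22 | ethyl (3R,4S)-3,4-dihydroxy-2,6,6-trimethylcyclohex-1-ene-1-carboxylate | CCOC(=O)C1=C(C)[C@@H](O)[C@@H](O)CC1(C)C | intermediate
23 | ethyl (3R,4S)-3,4-bis[(tert-butyldimethylsilyl)oxy]-2,6,6-trimethylcyclohex-1-ene-1-carboxylate | CCOC(=O)C1=C(C)[C@@H](O[Si](C)(C)C(C)(C)C)[C@@H](O[Si](C)(C)C(C)(C)C)CC1(C)C | intermediate
24 | [(3R,4S)-3,4-bis[(tert-butyldimethylsilyl)oxy]-2,6,6-trimethylcyclohex-1-en-1-yl]methanol | OCC1=C(C)[C@@H](O[Si](C)(C)C(C)(C)C)[C@@H](O[Si](C)(C)C(C)(C)C)CC1(C)C | intermediate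
25 | (3R,4S)-1-(bromomethyl)-3,4-bis[(tert-butyldimethylsilyl)oxy]-2,6,6-trimethylcyclohex-1-ene | BrCC1=C(C)[C@@H](O[Si](C)(C)C(C)(C)C)[C@@H](O[Si](C)(C)C(C)(C)C)CC1(C)C | intermediate
26 | {[(3R,4S)-3,4-bis[(tert-butyldimethylsilyl)oxy]-2,6,6-trimethylcyclohex-1-en-1-yl]methyl}triphenylphosphonium bromide | [Br-].c1ccc(cc1)[P+](CC1=C(C)[C@@H](O[Si](C)(C)C(C)(C)C)[C@@H](O[Si](C)(C)C(C)(C)C)CC1(C)C)(c1ccccc1)c1ccccc1 | intermediate
27 | {[(3R,4S)-3,4-bis[(tert-butyldimethylsilyl)oxy]-2,6,6-trimethylcyclohex-1-en-1-yl]methylidene}triphenylphosphorane | c1ccc(cc1)P(=CC1=C(C)[C@@H](O[Si](C)(C)C(C)(C)C)[C@@H](O[Si](C)(C)C(C)(C)C)CC1(C)C)(c1ccccc1)c1ccccc1 | intermediate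
28 | (all-E)-(3S,4R,3'R,6'R)-3,4,3'-tris[(tert-butyldimethylsilyl)oxy]-β,ε-carotene | CC1=C[C@H](O[Si](C)(C)C(C)(C)C)CC(C)(C)[C@H]1/C=C/C(C)=C/C=C/C(C)=C/C=C/C=C(C)/C=C/C=C(C)/C=C/C1=C(C)[C@@H](O[Si](C)(C)C(C)(C)C)[C@@H](O[Si](C)(C)C(C)(C)C)CC1(C)C | intermediate
29 | (all-E)-(3S,4R,3'R,6'R)-β,ε-carotene-3,4,3'-triol | CC1=C[C@H](O)CC(C)(C)[C@H]1/C=C/C(C)=C/C=C/C(C)=C/C=C/C=C(C)/C=C/C=C(C)/C=C/C1=C(C)[C@@H](O)[C@@H](O)CC1(C)C | target

**Totals**
Total step count: 17. Longest linear sequence: 11 steps (steps 1–9, 16, 17).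

**Steps most likely to fail**

Step 2. The enolate of the open dienone may be diverted from the Michael closure into Claisen attack on the ester carbonyl or into an aldol closure through an isopropylidene methyl group, both of which end in aromatisation, and the base meets an unpurified coupling mixture. The fallback avoids free enolates and separates the two events. Setting out from 3 and 4, the Negishi coupling is run as in step 2 but stopped before the base, and the pyran 7 is isolated by chromatography. Me3SiOTf and Et3N in CH2Cl2 at 0 °C should then trap its open tautomer as ethyl (3Z)-3-methyl-2-(propan-2-ylidene)-5-[(trimethylsilyl)oxy]hexa-3,5-dienoate F1. TiCl4 in CH2Cl2 at −78 °C effects an intramolecular Mukaiyama–Michael addition at the same two carbons, and aqueous work-up returns the route at 9.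

Step 5. Deprotonation of the hindered C1–H may be incomplete, or the proton may arrive on the face anti to the silyloxy group and give the cis ester. The fallback uses inversion at the carbinol instead of reliance on that face. Setting out from 20 (the antipodal alcohol of step 10), silylation gives ethyl (1RS,4S)-4-[(tert-butyldimethylsilyl)oxy]-2,6,6-trimethylcyclohex-2-ene-1-carboxylate F2. The same deprotonation and protonation, through the lithium enolate F3, then gives the cis ester ethyl (1R,4S)-4-[(tert-butyldimethylsilyl)oxy]-2,6,6-trimethylcyclohex-2-ene-1-carboxylate F4. Bu4NF frees ethyl (1R,4S)-4-hydroxy-2,6,6-trimethylcyclohex-2-ene-1-carboxylate F5. Mitsunobu inversion with 4-nitrobenzoic acid (PPh3, DIAD) gives ethyl (1R,4R)-2,6,6-trimethyl-4-[(4-nitrobenzoyl)oxy]cyclohex-2-ene-1-carboxylate F6. K2CO3 in EtOH at 0 °C gives ethyl (1R,4R)-4-hydroxy-2,6,6-trimethylcyclohex-2-ene-1-carboxylate F7, and silylation with TBSCl and imidazole returns the route at 13.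

Step 9. The metalated sulfone may self-condense, or the olefination may run with low E selectivity or on both formyl groups. The fallback is a Wittig olefination followed by isomerisation. Setting out from 14, CBr4 and PPh3 give tert-butyl{[(1R,4R)-4-(bromomethyl)-3,5,5-trimethylcyclohex-2-en-1-yl]oxy}dimethylsilane F8. Heating with PPh3 in MeCN gives {[(1R,4R)-4-[(tert-butyldimethylsilyl)oxy]-2,6,6-trimethylcyclohex-2-en-1-yl]methyl}triphenylphosphonium bromide F9. n-BuLi gives the ylide {[(1R,4R)-4-[(tert-butyldimethylsilyl)oxy]-2,6,6-trimethylcyclohex-2-en-1-yl]methylidene}triphenylphosphorane F10, which is condensed with excess 17; iodine-catalysed Z-to-E isomerisation of the new double bond returns the route at 19.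

Further compounds
F1 | step 2 | ethyl (3Z)-3-methyl-2-(propan-2-ylidene)-5-[(trimethylsilyl)oxy]hexa-3,5-dienoate | CCOC(=O)C(=C(C)C)/C(C)=C\C(=C)O[Si](C)(C)C
F2 | step 5 | ethyl (1RS,4S)-4-[(tert-butyldimethylsilyl)oxy]-2,6,6-trimethylcyclohex-2-ene-1-carboxylate | CCOC(=O)C1C(C)=C[C@@H](O[Si](C)(C)C(C)(C)C)CC1(C)C
F3 | step 5 | lithium ester enolate of F2 | CCOC([O-])=C1C(C)=C[C@@H](O[Si](C)(C)C(C)(C)C)CC1(C)C.[Li+]
F4 | step 5 | ethyl (1R,4S)-4-[(tert-butyldimethylsilyl)oxy]-2,6,6-trimethylcyclohex-2-ene-1-carboxylate | CC1=C[C@@H](O[Si](C)(C)C(C)(C)C)CC(C)(C)[C@H]1C(=O)OCC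
F5 | step 5 | ethyl (1R,4S)-4-hydroxy-2,6,6-trimethylcyclohex-2-ene-1-carboxylate | CC1=C[C@@H](O)CC(C)(C)[C@H]1C(=O)OCC
F6 | step 5 | ethyl (1R,4R)-2,6,6-trimethyl-4-[(4-nitrobenzoyl)oxy]cyclohex-2-ene-1-carboxylate | CC1=C[C@H](OC(=O)c2ccc(cc2)[N+](=O)[O-])CC(C)(C)[C@H]1C(=O)OCC
F7 | step 5 | ethyl (1R,4R)-4-hydroxy-2,6,6-trimethylcyclohex-2-ene-1-carboxylate | CC1=C[C@H](O)CC(C)(C)[C@H]1C(=O)OCC
F8 | step 9 | tert-butyl{[(1R,4R)-4-(bromomethyl)-3,5,5-trimethylcyclohex-2-en-1-yl]oxy}dimethylsilane | CC1=C[C@H](O[Si](C)(C)C(C)(C)C)CC(C)(C)[C@H]1CBr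
F9 | step 9 | {[(1R,4R)-4-[(tert-butyldimethylsilyl)oxy]-2,6,6-trimethylcyclohex-2-en-1-yl]methyl}triphenylphosphonium bromide | [Br-].CC1=C[C@H](O[Si](C)(C)C(C)(C)C)CC(C)(C)[C@H]1C[P+](c1ccccc1)(c1ccccc1)c1ccccc1
F10 | step 9 | {[(1R,4R)-4-[(tert-butyldimethylsilyl)oxy]-2,6,6-trimethylcyclohex-2-en-1-yl]methylidene}triphenylphosphorane | CC1=C[C@H](O[Si](C)(C)C(C)(C)C)CC(C)(C)[C@H]1C=P(c1ccccc1)(c1ccccc1)c1ccccc1
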